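**Retrosynthetic overview**
1. The target's γ-lactone (O2–C16) is formed last, by base-mediated acyl transfer from an iso-lactone closed on O14, with the freed 14-OH trapped as the acetate.
2. The 3,4-oxirane comes from hydroxyl-directed epoxidation of the macrocyclic allylic alcohol (free 2-OH).
3. The 14-membered ring is closed through the C1–C2 bond, the bond formed when geranylgeranyl diphosphate cyclises, by Cr(II)-mediated allylation of a C2 enal with a 3-(bromomethyl)butenolide; the single stereocentre C14 controls C1 and C2.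
4. The (S)-butenolide comes from a 17-carbon hydroxy aldehyde by D-proline α-aminoxylation and cis-Wittig olefination; the chain comes from (E,E)-farnesyl acetate plus a two-carbon hydrazone, and C-17 from formaldehyde.
5. Ring order: butenolide (temporary lactone) → carbocycle → oxirane → final lactone.

Assumption: cembrane numbering is used (C1 carries the C15(=C17)–C16 unit, C2 the lactone oxygen, C3/C4 the oxirane, C14 the acetate), so the target is (1R,2S,3R,4R,14S,7E,11E); isomerically pure (2E,6E)-farnesyl acetate is taken as commercial.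

**Route**

Step 1
Reactants: 1 (2E,6E)-farnesyl acetate
Product: 2 (2E,6E,10E)-12-hydroxy-3,7,11-trimethyldodeca-2,6,10-trien-1-yl acetate
Conditions: SeO2 (cat.), t-BuOOH, salicylic acid (cat.), CH2Cl2, 0 °C → rt
Reagents that add atoms: tert-butyl hydroperoxide, CC(C)(C)OO
Why: The Sharpless SeO2/t-BuOOH allylic oxidation (ene reaction then [2,3]-sigmatropic shift) hydroxylates the (E)-methyl of the terminal, most electron-rich alkene while the allylic acetate deactivates the C2=C3 end, and no stereocentre is formed.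

Step 2
Reactants: 2 (2E,6E,10E)-12-hydroxy-3,7,11-trimethyldodeca-2,6,10-trien-1-yl acetate
Product: 3 (2E,6E,10E)-12-bromo-3,7,11-trimethyldodeca-2,6,10-trien-1-yl acetate
Conditions: CBr4, PPh3, CH2Cl2, 0 °C
Reagents that add atoms: tetrabromomethane, BrC(Br)(Br)Br
Why: The Appel reaction converts the primary allylic alcohol into the bromide by SN2 displacement of the alkoxyphosphonium ion under neutral conditions, without allylic transposition or loss of the acetate.

Step 3
Reactants: 3 (2E,6E,10E)-12-bromo-3,7,11-trimethyldodeca-2,6,10-trien-1-yl acetate; 4 acetaldehyde N,N-dimethylhydrazone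
Product: 8 (4E,8E,12E)-14-hydroxy-4,8,12-trimethyltetradeca-4,8,12-trienal, via lithiated hydrazone 5 (not isolated), via hydrazone acetate 6 (not isolated), via hydrazone alcohol 7 (not isolated)
Conditions: 4, LDA, THF, 0 °C; cannulate into 3, −78 °C; then MeOH, K2CO3, rt; then sat. aq. oxalic acid, Et2O, rt
Reagents that add atoms: water, O
Why: In this Corey–Enders azaenolate alkylation the SN2 attack on the primary allylic bromide at −78 °C is much faster than attack on the acetate, the acetate is then removed by K2CO3/MeOH transesterification and the base-stable hydrazone is hydrolysed by aqueous acid, giving the two-carbon-homologated aldehyde with no stereocentre formed.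

Step 4
Reactants: 8 (4E,8E,12E)-14-hydroxy-4,8,12-trimethyltetradeca-4,8,12-trienal; 9 methyl (triphenylphosphoranylidene)acetate
Product: 13 (5S)-5-[(2E,6E,10E)-12-hydroxy-2,6,10-trimethyldodeca-2,6,10-trien-1-yl]furan-2(5H)-one, via anilinooxy aldehyde 10 (not isolated), via (Z)-anilinooxy enoate 11 (not isolated), via (Z)-hydroxy enoate 12 (not isolated)
Conditions: PhNO (0.95 equiv), D-proline (20 mol %), MeCN, −20 °C; then MeOH, 9, −20 → 0 °C; then Cu(OAc)2 (30 mol %), rt; PPTS (cat.)
Reagents that add atoms: nitrosobenzene, O=Nc1ccccc1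
Why: D-proline-catalysed α-aminoxylation (the enamine attacks the oxygen of PhN=O on the face fixed by the carboxylic acid hydrogen bond, mirror image of the L-proline → (R) outcome) sets C14 as (S), the base-free cis-selective Wittig reaction of an α-oxygenated aldehyde in methanol gives mainly the (Z)-enoate, and Cu(II)-catalysed N–O cleavage frees the γ-hydroxyl, which lactonises onto the cis ester (the E isomer cannot cyclise and is separated).

Step 5
Reactants: 13 (5S)-5-[(2E,6E,10E)-12-hydroxy-2,6,10-trimethyldodeca-2,6,10-trien-1-yl]furan-2(5H)-one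
Product: 14 (5S)-3-(hydroxymethyl)-5-[(2E,6E,10E)-12-hydroxy-2,6,10-trimethyldodeca-2,6,10-trien-1-yl]furan-2(5H)-one
Conditions: 37 % aq. HCHO (5 equiv), PBu3 (20 mol %), MeOH–CHCl3, rt
Reagents that add atoms: formaldehyde, C=O
Why: The Morita–Baylis–Hillman hydroxymethylation (phosphine conjugate addition at C1, aldol of the enolate with formaldehyde at C15, loss of the phosphine) installs C17 on the α-carbon, and the weakly basic phosphine in a protic medium should not deprotonate the γ-position, so C14 is retained.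

Step 6
Reactants: 14 (5S)-3-(hydroxymethyl)-5-[(2E,6E,10E)-12-hydroxy-2,6,10-trimethyldodeca-2,6,10-trien-1-yl]furan-2(5H)-one
Product: 15 (2E,6E,10E)-12-[(2S)-4-(hydroxymethyl)-5-oxo-2,5-dihydrofuran-2-yl]-3,7,11-trimethyldodeca-2,6,10-trienal
Conditions: activated MnO2 (15 equiv), CH2Cl2, rt, monitored
Reagents that add atoms: none
Why: MnO2 allylic oxidation is fast for the electron-rich geraniol-type alcohol and very slow for the hydroxymethyl group on the electron-poor butenolide alkene, so only the (E)-enal is formed.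

Step 7
Reactants: 15 (2E,6E,10E)-12-[(2S)-4-(hydroxymethyl)-5-oxo-2,5-dihydrofuran-2-yl]-3,7,11-trimethyldodeca-2,6,10-trienal
Product: 16 (2E,6E,10E)-12-[(2S)-4-(bromomethyl)-5-oxo-2,5-dihydrofuran-2-yl]-3,7,11-trimethyldodeca-2,6,10-trienal
Conditions: NBS, Me2S, CH2Cl2, −30 → 0 °C (pre-formed complex)
Reagents that add atoms: N-bromosuccinimide, O=C1CCC(=O)N1Br
Why: The Corey–Kim bromination (bromide displaces the alkoxysulfonium ion) is the standard neutral conversion of Baylis–Hillman-type allylic alcohols into allylic bromides and spares the enal, the trisubstituted alkenes and the base-sensitive C14 centre.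

Step 8
Reactants: 16 (2E,6E,10E)-12-[(2S)-4-(bromomethyl)-5-oxo-2,5-dihydrofuran-2-yl]-3,7,11-trimethyldodeca-2,6,10-trienal
Product: 19 (1S,2R,14S,3E,7E,11E)-2-hydroxycembra-3,7,11,15(17)-tetraen-16,14-olide, via allylchromium species 17 (not isolated), via chromium alkoxide 18 (not isolated)
Conditions: CrCl2 (8 equiv), 4 Å MS, THF, rt, syringe-pump addition of 16 (final 2 mM); then H2O
Reagents that add atoms: none
Why: This Nozaki–Hiyama–Kishi allylation closes the 14-membered ring through the C1–C2 bond with γ-attack giving the exocyclic methylene; the butenolide locks C14 trans to CH2Cr so the chair Zimmerman–Traxler transition state gives the 1,2-anti adduct, the enal adds to the face of C1 opposite the C13 chain on C14 (trans-disubstituted lactone), so C14 sets both C1 and C2, and vinylogous β-elimination is blocked because the C14–O bond lies in the plane of the allyl unit.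

Step 9
Reactants: 19 (1S,2R,14S,3E,7E,11E)-2-hydroxycembra-3,7,11,15(17)-tetraen-16,14-olide
Product: 20 (1S,2S,3R,4R,14S,7E,11E)-3,4-epoxy-2-hydroxycembra-7,11,15(17)-trien-16,14-olide
Conditions: VO(acac)2 (5 mol %), t-BuOOH (1.5 equiv, decane), CH2Cl2, 0 °C
Reagents that add atoms: tert-butyl hydroperoxide, CC(C)(C)OO
Why: The Sharpless–Michaelson hydroxyl-directed epoxidation reacts only at the allylic-alcohol alkene, and A(1,3) strain between C2 and the cis methyl on C4 holds H2 in the alkene plane so oxygen is delivered to the face bearing the OH (threo selectivity, also the peripheral face), setting C3 and C4 as (3R,4R).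

Step 10
Reactants: 20 (1S,2S,3R,4R,14S,7E,11E)-3,4-epoxy-2-hydroxycembra-7,11,15(17)-trien-16,14-olide
Product: 22 (1R,2S,3R,4R,14S,7E,11E)-14-acetoxy-3,4-epoxycembra-7,11,15(17)-trien-16,2-olide, via translactonised alcohol 21 (not isolated)
Conditions: DBU (1.2 equiv), CH2Cl2, rt, 1 h; then Ac2O (1.1 equiv, added over 2 h), 0 °C
Reagents that add atoms: acetic anhydride, CC(=O)OC(C)=O
Why: Proposed new method: DBU promotes reversible 1,3-O-to-O acyl transfer through a bicyclic tetrahedral intermediate so that 20 and the isomeric C2-lactone 21 interconvert, and the unhindered 14-OH of 21 is acetylated much faster than the epoxide-flanked, hydrogen-bonded 2-OH of 20 (Curtin–Hammett control), draining the equilibrium to the target with no stereocentre touched; the closest known reactions are base-mediated translactonisation of β-(1-hydroxyalkyl)-α-methylene-γ-butyrolactones and selective acylation of the less hindered hydroxyl of a diol.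

**Compound list**

1 | (2E,6E)-farnesyl acetate, (2E,6E)-3,7,11-trimethyldodeca-2,6,10-trien-1-yl acetate | CC(=O)OC/C=C(\C)CC/C=C(\C)CCC=C(C)C | starting material
2 | (2E,6E,10E)-12-hydroxy-3,7,11-trimethyldodeca-2,6,10-trien-1-yl acetate | CC(=O)OC/C=C(\C)CC/C=C(\C)CC/C=C(\C)CO | intermediate
3 | (2E,6E,10E)-12-bromo-3,7,11-trimethyldodeca-2,6,10-trien-1-yl acetate | CC(=O)OC/C=C(\C)CC/C=C(\C)CC/C=C(\C)CBr | intermediate
4 | acetaldehyde N,N-dimethylhydrazone | CC=NN(C)C | starting material
5 | lithiated acetaldehyde N,N-dimethylhydrazone (azaenolate) | [Li]CC=NN(C)C | intermediate (not isolated)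
6 | (2E,6E,10E)-14-(dimethylhydrazinylidene)-3,7,11-trimethyltetradeca-2,6,10-trien-1-yl acetate | CC(=O)OC/C=C(\C)CC/C=C(\C)CC/C=C(\C)CCC=NN(C)C | intermediate (not isolated)
7 | (2E,6E,10E)-14-(dimethylhydrazinylidene)-3,7,11-trimethyltetradeca-2,6,10-trien-1-ol | OC/C=C(\C)CC/C=C(\C)CC/C=C(\C)CCC=NN(C)C | intermediate (not isolated)
8 | (4E,8E,12E)-14-hydroxy-4,8,12-trimethyltetradeca-4,8,12-trienal | OC/C=C(\C)CC/C=C(\C)CC/C=C(\C)CCC=O | intermediate
9 | methyl (triphenylphosphoranylidene)acetate | COC(=O)C=P(c1ccccc1)(c1ccccc1)c1ccccc1 | starting material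
10 | (2S,4E,8E,12E)-14-hydroxy-4,8,12-trimethyl-2-[(phenylamino)oxy]tetradeca-4,8,12-trienal | O=C[C@@H](ONc1ccccc1)C/C(C)=C/CC/C(C)=C/CC/C(C)=C/CO | intermediate (not isolated)
11 | methyl (2Z,4S,6E,10E,14E)-16-hydroxy-6,10,14-trimethyl-4-[(phenylamino)oxy]hexadeca-2,6,10,14-tetraenoate | COC(=O)/C=C\[C@@H](ONc1ccccc1)C/C(C)=C/CC/C(C)=C/CC/C(C)=C/CO | intermediate (not isolated)
12 | methyl (2Z,4S,6E,10E,14E)-4,16-dihydroxy-6,10,14-trimethylhexadeca-2,6,10,14-tetraenoate | COC(=O)/C=C\[C@@H](O)C/C(C)=C/CC/C(C)=C/CC/C(C)=C/CO | intermediate (not isolated)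
13 | (5S)-5-[(2E,6E,10E)-12-hydroxy-2,6,10-trimethyldodeca-2,6,10-trien-1-yl]furan-2(5H)-one | O=C1C=C[C@H](C/C(C)=C/CC/C(C)=C/CC/C(C)=C/CO)O1 | intermediate
14 | (5S)-3-(hydroxymethyl)-5-[(2E,6E,10E)-12-hydroxy-2,6,10-trimethyldodeca-2,6,10-trien-1-yl]furan-2(5H)-one | O=C1C(CO)=C[C@H](C/C(C)=C/CC/C(C)=C/CC/C(C)=C/CO)O1 | intermediate
15 | (2E,6E,10E)-12-[(2S)-4-(hydroxymethyl)-5-oxo-2,5-dihydrofuran-2-yl]-3,7,11-trimethyldodeca-2,6,10-trienal | O=C1C(CO)=C[C@H](C/C(C)=C/CC/C(C)=C/CC/C(C)=C/C=O)O1 | intermediate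
16 | (2E,6E,10E)-12-[(2S)-4-(bromomethyl)-5-oxo-2,5-dihydrofuran-2-yl]-3,7,11-trimethyldodeca-2,6,10-trienal | O=C1C(CBr)=C[C@H](C/C(C)=C/CC/C(C)=C/CC/C(C)=C/C=O)O1 | intermediate
17 | allylchromium(III) dichloride derived from 16 (Cr on C17, solvent ligands omitted) | O=C1C(C[Cr](Cl)Cl)=C[C@H](C/C(C)=C/CC/C(C)=C/CC/C(C)=C/C=O)O1 | intermediate (not isolated)
18 | chromium(III) 2-alkoxide of 19 | C=C1C(=O)O[C@@H]2[C@@H]1[C@H](O[Cr](Cl)Cl)/C=C(\C)CC/C=C(\C)CC/C=C(\C)C2 | intermediate (not isolated)
19 | (1S,2R,14S,3E,7E,11E)-2-hydroxycembra-3,7,11,15(17)-tetraen-16,14-olide (carbocycle trans-fused at C14–C1 to an α-methylene-γ-butyrolactone closed on O14; free allylic 2-OH) | C=C1C(=O)O[C@@H]2[C@@H]1[C@H](O)/C=C(\C)CC/C=C(\C)CC/C=C(\C)C2 | intermediate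
20 | (1S,2S,3R,4R,14S,7E,11E)-3,4-epoxy-2-hydroxycembra-7,11,15(17)-trien-16,14-olide | C=C1C(=O)O[C@@H]2[C@@H]1[C@H](O)[C@H]1O[C@]1(C)CC/C=C(\C)CC/C=C(\C)C2 | intermediate
21 | (1R,2S,3R,4R,14S,7E,11E)-3,4-epoxy-14-hydroxycembra-7,11,15(17)-trien-16,2-olide | C=C1C(=O)O[C@H]2[C@H]1[C@@H](O)C/C(C)=C/CC/C(C)=C/CC[C@@]1(C)O[C@H]21 | intermediate (not isolated)
22 | (1R,2S,3R,4R,14S,7E,11E)-14-acetoxy-3,4-epoxycembra-7,11,15(17)-trien-16,2-olide (CNP0294029.1) | C=C1C(=O)O[C@H]2[C@H]1[C@@H](OC(C)=O)C/C(C)=C/CC/C(C)=C/CC[C@@]1(C)O[C@H]21 | target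

The descriptors at C1 and C2 change between 19, 20 and 21/22 only because the CIP priorities change (free OH versus acylated O, alkene versus oxirane); the geometry is the same throughout.

**Count and risks**

Total steps: 10. Longest linear sequence: 10 steps from 1.

The three steps most likely to fail:

Step 8 (macrocyclisation). Oligomerisation, reduction of the bromide, or insufficient facial control at C1 are possible. The fallback sets out from 16 and closes the ring by a metal-reductant-free intramolecular allylboration. Borylation at C17 (B2pin2, Pd2(dba)3 cat., toluene, rt) gives the formyl allylboronate F1, which is isolable because ester-substituted allylboronates react sluggishly. Heating at high dilution (toluene, 80 °C, 2 mM, or cat. Sc(OTf)3 at 0 °C) takes it through the same ring-locked chair transition state to the pinacol borate F2, and aqueous work-up comes back to the route at 19.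

Step 10 (direction of the acyl transfer). The equilibrium may lie on the side of 20, or 20 may be acetylated directly at O2. The fallback sets out from 20 and differentiates the two hydroxyls in the ring-opened form. LiOH (1.05 equiv, THF–H2O, 0 °C) gives the lithium seco-carboxylate F3 and MeI in DMF gives the dihydroxy methyl ester F4. The unhindered 14-OH is acetylated selectively (Ac2O, 2,4,6-collidine, −40 °C, or lipase with vinyl acetate) to the 14-acetate F5. Catalytic DBU then closes the only free hydroxyl (2-OH) onto the methyl ester, coming back to the route at the target 22.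

Step 5 (Baylis–Hillman on the butenolide). The reaction may be slow, or γ-deprotonation may erode C14. The fallback sets out from 13 and introduces C17 by cross-coupling instead of enolate chemistry: α-iodination (I2, pyridine, CH2Cl2) gives the 3-iodobutenolide F6, and Stille coupling with (tributylstannyl)methanol (Pd(PPh3)4, dioxane, 80 °C) comes back to the route at 14.

Further compounds
F1 | step 8 | (2E,6E,10E)-3,7,11-trimethyl-12-{(2S)-5-oxo-4-[(4,4,5,5-tetramethyl-1,3,2-dioxaborolan-2-yl)methyl]-2,5-dihydrofuran-2-yl}dodeca-2,6,10-trienal | O=C1C(CB2OC(C)(C)C(C)(C)O2)=C[C@H](C/C(C)=C/CC/C(C)=C/CC/C(C)=C/C=O)O1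
F2 | step 8 | pinacol borate (2-O-Bpin) of 19 | C=C1C(=O)O[C@@H]2[C@@H]1[C@H](OB3OC(C)(C)C(C)(C)O3)/C=C(\C)CC/C=C(\C)CC/C=C(\C)C2
F3 | step 10 | lithium (1R,2S,3R,4R,14S,7E,11E)-3,4-epoxy-2,14-dihydroxycembra-7,11,15(17)-trien-16-oate | C=C(C(=O)[O-])[C@@H]1[C@@H](O)C/C(C)=C/CC/C(C)=C/CC[C@@]2(C)O[C@@H]2[C@H]1O.[Li+]
F4 | step 10 | methyl (1R,2S,3R,4R,14S,7E,11E)-3,4-epoxy-2,14-dihydroxycembra-7,11,15(17)-trien-16-oate | C=C(C(=O)OC)[C@@H]1[C@@H](O)C/C(C)=C/CC/C(C)=C/CC[C@@]2(C)O[C@@H]2[C@H]1O
F5 | step 10 | methyl (1S,2S,3R,4R,14S,7E,11E)-14-acetoxy-3,4-epoxy-2-hydroxycembra-7,11,15(17)-trien-16-oate | C=C(C(=O)OC)[C@@H]1[C@@H](OC(C)=O)C/C(C)=C/CC/C(C)=C/CC[C@@]2(C)O[C@@H]2[C@H]1O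
F6 | step 5 | (5S)-3-iodo-5-[(2E,6E,10E)-12-hydroxy-2,6,10-trimethyldodeca-2,6,10-trien-1-yl]furan-2(5H)-one | O=C1C(I)=C[C@H](C/C(C)=C/CC/C(C)=C/CC/C(C)=C/CO)O1
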